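If a yield curve bends, read the bend before you run anything.

| flask | substrate | gas phase | remark | time |
|---|---|---|---|---|
| grey | 0.13 M | 12 mM (held) | run made earlier |  |
| ochre | 0.29 M | 12 mM (held) | run made earlier |  |
| flask | 0.19 M | 12 mM (held) |  | 50 min |

| run | time / min | target / % |
|---|---|---|
| grey | 4.00 | 4.3 |
| grey | 10.0 | 9.7 |
| grey | 20.0 | 16.6 |
| grey | 50.0 | 30.1 |
| ochre | 12.0 | 11.3 |
| ochre | 25.0 | 18.4 |
| ochre | 40.0 | 24.8 |
| ochre | 50.0 | 27.4 |

(each reading ± 0.3 percentage points)

* amount of target at 50 min, in percent of the substrate charged
* the change that raises the amount of target at 50 min, in percent of the substrate charged most ("none" if none brings more than 2 percentage points) (delta / zeta / none)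
* amount of target at 50 min, in percent of the substrate charged, after zeta

- delta: doubling the transfer coefficient of the gas phase, all else as stated
- zeta: doubling the saturation concentration of gas phase, all else as stated

- at the start none of the gas phase is in solution

Write the yield of target as y = Y(1 − exp(−t/τ)), the integral of a net rate of gain that fades exponentially. This form gives y(2t)/y(t) = 1 + exp(−t/τ). The ochre run was read at 25.0 min and 50.0 min, so that pair gives τ = 35.0 min, the fade time: the time, as read from the curve, in which the net gain of target, making minus loss, falls by a factor e.

Now place the flask. Interpolate the 50.0 min readings linearly in charge, and 0.19 M gives 29.1%. Divide by 1 − exp(−t/τ) to get the plateau, 38.2%. Divide that by τ to get the starting constant s = 0.0109 min⁻¹, pseudo-first-order at held gas.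

Next, double the gas. Assume s follows [dissolved gas]. Faster making also spends substrate sooner, so add s to 1/τ. The fade time shortens to 25.3 min, and zeta gives 47.7%.

The weak link is τ, which rests on one pair. Test it on grey. Scaled to its last reading, the grey plateau is 39.6%. The curve then gives 4.28% against 4.3% and 17.2% against 16.6%. That second miss is 0.60 percentage points, with a scatter of 0.3 points. Keep τ as a rough reading. The first point shows no lag, so expect little from delta.

The forecast gives 29.1%, names zeta, and puts zeta at 45%, lower than my figure. It warns: “I assume the gas is a first-order reactant, though the runs never varied it.”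

The flask gives 28.9%. Zeta gives 46.3%, a gain of 17 points, and delta gains 0.095 points.

    gas phase ⇌ dissolved gas, rate k1*(csat - [dissolved gas]) (kL = 0.258 s⁻¹)
    substrate + dissolved gas → target (k = 0.0151 M⁻¹ s⁻¹)
    substrate → side product A (k = 8.74 × 10⁻⁵ s⁻¹)
    target ⇌ isomer of the product (K = 0.500, k = 1.09 × 10⁻⁴ s⁻¹)
    substrate + target → side product B (k = 4.94 × 10⁻⁴ M⁻¹ s⁻¹)

In this flask target is made 5.88 times as fast as it is used up at 16.0 min, but 2.33 times at 50.0 min, a ratio that falls and stays above one. Carry τ through that result: 28.9% sets a plateau of 38.0% and predicts 34.1% at 80 min, where the same flask holds 34.2%.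

Readings and results are simulated for an exercise; noise was put on by code.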